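**Plan**

- Retrosynthesis: the methoxy oxygen on the methoxy ring is traced back to a formyl carbon (Baeyer–Villiger, then O‑methylation). All four C–Br bonds are then cut in one operation. Last, the diaryl ether C–O bond is cut to give catechol and 2‑fluorobenzaldehyde.
- Forward: both benzene rings are bought and no ring is formed. The ether is joined first by SNAr, the four bromines follow in one flask, then come phenol protection, CHO → OH, O‑methylation and deprotection.
- Enabling feature: on the methoxy ring the two bromines sit ortho and para to the diaryl ether oxygen and both meta to the ring carbon bearing OMe. On the phenol ring they sit ortho and para to the hydroxyl oxygen. With a formyl group on the future OMe carbon, the ether oxygen (ortho/para) and CHO (meta) select the same two ring carbons.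
- Stereochemistry: the target has no stereocentre and the diaryl ether axis is not configurationally stable, so the structure given is a single achiral compound and no stereocontrol is needed.

Key step: step 2

**Route**

Step 1
Reactants: 1 catechol (benzene‑1,2‑diol); 2 2‑fluorobenzaldehyde
Product: 3 2‑(2‑hydroxyphenoxy)benzaldehyde
Conditions: 1 (3 equiv), K2CO3 (1.5 equiv), DMF, 90 °C, N2
Reagents that add atoms: none
Why: Nucleophilic aromatic substitution (SNAr) in which the ortho‑formyl group stabilises the Meisenheimer adduct and fluoride is the best leaving group, while the excess of catechol under nitrogen should suppress arylation of the second hydroxyl and oxidative loss of the catecholate.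

Step 2
Reactants: 3 2‑(2‑hydroxyphenoxy)benzaldehyde
Product: 7 3,5‑dibromo‑2‑(3,5‑dibromo‑2‑hydroxyphenoxy)benzaldehyde, via monobromide 4 (not isolated), via dibromide 5 (not isolated), via tribromide 6 (not isolated)
Conditions: NBS (2.05 equiv), TFA, 0 °C → rt, dark; then conc. H2SO4 (TFA/H2SO4 ca. 4:1), NBS (2.15 equiv, in portions), rt → 45 °C; aq. NaHSO3 quench
Reagents that add atoms: N‑bromosuccinimide, O=C1CCC(=O)N1Br
Why: Four successive electrophilic aromatic substitutions (Wheland intermediate, then proton loss) run in one flask: in TFA alone the bromonium source should attack only the phenol ring, para and then ortho to the free OH (4, 5), and added sulfuric acid raises the electrophilicity enough for the formyl‑bearing ring, which should take bromine para (6) and then ortho to the ether oxygen. The closest known reaction types are the 4,6‑dibromination of 2‑alkoxyphenols and the NBS/strong‑acid bromination of deactivated benzaldehydes and 2‑alkoxybenzaldehydes at C3 and C5. No ring is closed and no stereocentre is formed. Regioselectivity is needed on both rings: on the phenol ring the free OH outranks the aryloxy oxygen as director, and on the aldehyde ring the ether oxygen (ortho/para) and the formyl group (meta) converge on C3 and C5, whereas a methoxy group at the formyl carbon would have sent bromine para to itself. The weak point is chemoselectivity between the slow fourth substitution and a fifth bromination of the phenol ring; it rests on the two open positions of that ring being meta to OH and each flanked by two substituents, on a TFA–H2SO4 medium in which the aldehyde is not fully protonated, and on metering the last equivalent of NBS. Brominating the phenol ring before the sulfuric acid is added should also avoid sulfonation and acid‑catalysed phenol–aldehyde condensation, and the aldehyde should survive the anhydrous, dark, non‑radical medium.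

Step 3
Reactants: 7 3,5‑dibromo‑2‑(3,5‑dibromo‑2‑hydroxyphenoxy)benzaldehyde
Product: 8 3,5‑dibromo‑2‑[3,5‑dibromo‑2‑(methoxymethoxy)phenoxy]benzaldehyde
Conditions: MOMCl (1.5 equiv), i‑Pr2NEt (2 equiv), CH2Cl2, 0 °C → rt
Reagents that add atoms: chloromethyl methyl ether, COCCl
Why: O‑Alkylation of the acidic dibromophenol by the highly reactive α‑chloro ether (MOM protection) leaves the aldehyde and the aryl bromides untouched and ensures that only the hydroxyl released in step 4 is methylated in step 5.

Step 4
Reactants: 8 3,5‑dibromo‑2‑[3,5‑dibromo‑2‑(methoxymethoxy)phenoxy]benzaldehyde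
Product: 10 3,5‑dibromo‑2‑[3,5‑dibromo‑2‑(methoxymethoxy)phenoxy]phenol, via aryl formate 9 (not isolated)
Conditions: mCPBA (2 equiv), CH2Cl2, rt → 40 °C; aq. Na2S2O3/NaHCO3 wash; then K2CO3 (cat.), MeOH, rt
Reagents that add atoms: 3‑chloroperbenzoic acid, O=C(OO)c1cccc(Cl)c1
Why: Baeyer–Villiger (Dakin‑type) oxidation in which the aryl group, supported by its ortho aryloxy donor, should migrate in the Criegee adduct in preference to hydride to give formate 9, which mild base transesterifies with methanol; the MOM ether, the C–Br bonds and the diaryl ether are inert to both stages.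

Step 5
Reactants: 10 3,5‑dibromo‑2‑[3,5‑dibromo‑2‑(methoxymethoxy)phenoxy]phenol
Product: 11 1,5‑dibromo‑3‑(2,4‑dibromo‑6‑methoxyphenoxy)‑2‑(methoxymethoxy)benzene
Conditions: MeI (1.5 equiv), K2CO3 (2 equiv), DMF, rt
Reagents that add atoms: iodomethane, CI
Why: Williamson ether synthesis (SN2 at iodomethane) on the only free hydroxyl, run at room temperature so that the phenoxide has no chance of Smiles‑type attack on the unactivated neighbouring ring.

Step 6
Reactants: 11 1,5‑dibromo‑3‑(2,4‑dibromo‑6‑methoxyphenoxy)‑2‑(methoxymethoxy)benzene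
Product: 12 2,4‑dibromo‑6‑(2,4‑dibromo‑6‑methoxyphenoxy)phenol (target)
Conditions: HCl (ca. 1 M in MeOH), 50 °C
Reagents that add atoms: none
Why: Acid‑catalysed cleavage of the MOM acetal through its oxocarbenium ion, which methanol traps, should free the phenol while the aryl methyl ether, the diaryl ether and the four C–Br bonds are stable to methanolic HCl.

**Compound list**

1 | catechol (benzene‑1,2‑diol) | Oc1ccccc1O | starting material
2 | 2‑fluorobenzaldehyde | O=Cc1ccccc1F | starting material
3 | 2‑(2‑hydroxyphenoxy)benzaldehyde | O=Cc1ccccc1Oc1ccccc1O | intermediate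
4 | 2‑(5‑bromo‑2‑hydroxyphenoxy)benzaldehyde (monobromide) | O=Cc1ccccc1Oc1cc(Br)ccc1O | intermediate
5 | 2‑(3,5‑dibromo‑2‑hydroxyphenoxy)benzaldehyde (dibromide) | O=Cc1ccccc1Oc1cc(Br)cc(Br)c1O | intermediate
6 | 5‑bromo‑2‑(3,5‑dibromo‑2‑hydroxyphenoxy)benzaldehyde (tribromide) | O=Cc1cc(Br)ccc1Oc1cc(Br)cc(Br)c1O | intermediate
7 | 3,5‑dibromo‑2‑(3,5‑dibromo‑2‑hydroxyphenoxy)benzaldehyde | O=Cc1cc(Br)cc(Br)c1Oc1cc(Br)cc(Br)c1O | intermediate
8 | 3,5‑dibromo‑2‑[3,5‑dibromo‑2‑(methoxymethoxy)phenoxy]benzaldehyde | O=Cc1cc(Br)cc(Br)c1Oc1cc(Br)cc(Br)c1OCOC | intermediate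
9 | 3,5‑dibromo‑2‑[3,5‑dibromo‑2‑(methoxymethoxy)phenoxy]phenyl formate | O=COc1cc(Br)cc(Br)c1Oc1cc(Br)cc(Br)c1OCOC | intermediate
10 | 3,5‑dibromo‑2‑[3,5‑dibromo‑2‑(methoxymethoxy)phenoxy]phenol | Oc1cc(Br)cc(Br)c1Oc1cc(Br)cc(Br)c1OCOC | intermediate
11 | 1,5‑dibromo‑3‑(2,4‑dibromo‑6‑methoxyphenoxy)‑2‑(methoxymethoxy)benzene | COc1cc(Br)cc(Br)c1Oc1cc(Br)cc(Br)c1OCOC | intermediate
12 | 2,4‑dibromo‑6‑(2,4‑dibromo‑6‑methoxyphenoxy)phenol | COc1cc(Br)cc(Br)c1Oc1cc(Br)cc(Br)c1O | target

**Step count and risks**

Total steps: 6. Longest linear sequence: 6 steps (1 and 2 → 12).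

Steps most likely to fail:

1. Step 2. The fourth substitution (C3 of the aldehyde ring, ortho to the ether oxygen, meta to CHO and to the first bromine) is slow. The reaction may stall at the tribromide stage, or a fifth bromination of the phenol ring at its remaining positions may compete. The fallback sets out from 1 and comes back at 7. The two bromines of the aldehyde ring are bought in: excess catechol 1 is arylated with the catalogue compound 3,5‑dibromo‑2‑fluorobenzaldehyde F1 (K2CO3, DMF, not above 60 °C). The fluoride ortho to the formyl group is the only activated leaving group, so this should give 3,5‑dibromo‑2‑(2‑hydroxyphenoxy)benzaldehyde F2. Only the phenol ring is then brominated under mild conditions (NBS, 2.05 equiv, MeCN, 0 °C → rt) that leave the deactivated ring alone. This passes through 3,5‑dibromo‑2‑(5‑bromo‑2‑hydroxyphenoxy)benzaldehyde F3 and should arrive at 7.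

2. Step 4. With two bromines on the migrating ring, hydride migration in the Criegee adduct may overtake aryl migration and lead to the carboxylic acid; slow oxidation may also expose the MOM ether to the acidic medium for too long. The fallback sets out from 8 and comes back at 10. Hydride is removed as a competitor by going through the methyl ketone. MeMgBr (THF, −78 °C) should add to the aldehyde to give racemic 1‑{3,5‑dibromo‑2‑[3,5‑dibromo‑2‑(methoxymethoxy)phenoxy]phenyl}ethanol F4. Dess–Martin periodinane should oxidise it to 1‑{3,5‑dibromo‑2‑[3,5‑dibromo‑2‑(methoxymethoxy)phenoxy]phenyl}ethanone F5. Baeyer–Villiger oxidation with Na2HPO4‑buffered trifluoroperacetic acid, where aryl competes only with methyl, should give 3,5‑dibromo‑2‑[3,5‑dibromo‑2‑(methoxymethoxy)phenoxy]phenyl acetate F6. Methanolysis (K2CO3, MeOH, rt) then delivers 10.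

3. Step 1. The product phenoxide may be arylated a second time, and the catecholate may be oxidised in hot basic DMF, so conversion to the mono‑ether may be poor. The fallback sets out from 2 and comes back at 3. A nucleophile with a single hydroxyl is used: 2‑methoxyphenol (guaiacol) F7 and 2 (K2CO3, DMF, 100 °C) should give 2‑(2‑methoxyphenoxy)benzaldehyde F8 by the same SNAr. The methyl ether is then cleaved with BBr3 (CH2Cl2, −78 → 0 °C), which diaryl ethers and aryl aldehydes tolerate, to give 3.

**Further compounds**

F1 | step 2 | 3,5‑dibromo‑2‑fluorobenzaldehyde | O=Cc1cc(Br)cc(Br)c1F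
F2 | step 2 | 3,5‑dibromo‑2‑(2‑hydroxyphenoxy)benzaldehyde | O=Cc1cc(Br)cc(Br)c1Oc1ccccc1O
F3 | step 2 | 3,5‑dibromo‑2‑(5‑bromo‑2‑hydroxyphenoxy)benzaldehyde | O=Cc1cc(Br)cc(Br)c1Oc1cc(Br)ccc1O
F4 | step 4 | 1‑{3,5‑dibromo‑2‑[3,5‑dibromo‑2‑(methoxymethoxy)phenoxy]phenyl}ethanol (racemic) | CC(O)c1cc(Br)cc(Br)c1Oc1cc(Br)cc(Br)c1OCOC
F5 | step 4 | 1‑{3,5‑dibromo‑2‑[3,5‑dibromo‑2‑(methoxymethoxy)phenoxy]phenyl}ethanone | CC(=O)c1cc(Br)cc(Br)c1Oc1cc(Br)cc(Br)c1OCOC
F6 | step 4 | 3,5‑dibromo‑2‑[3,5‑dibromo‑2‑(methoxymethoxy)phenoxy]phenyl acetate | CC(=O)Oc1cc(Br)cc(Br)c1Oc1cc(Br)cc(Br)c1OCOC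
F7 | step 1 | 2‑methoxyphenol (guaiacol) | COc1ccccc1O
F8 | step 1 | 2‑(2‑methoxyphenoxy)benzaldehyde | COc1ccccc1Oc1ccccc1C=O
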